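Ring A and the spiro atom C7 are made in one photochemical operation, an intramolecular de Mayo reaction. With C2 and C10 written as ketones they are 1,5-related through C7–C8–C9, the imprint of an enol–alkene [2+2] cycloaddition and retro-aldol cleavage. Irradiating an acyclic, enolised 2,4-diketone that carries the C5 silyl ether, the C6 gem-dimethyl group and a C7=C8 methylidene with an allyl arm (C12, C11) forms C2–C7 and C8–C9, closes ring A, sets C7 from C5 and releases the 3-oxobutyl arm. Double methylenation and ring-closing metathesis then close ring B; C5 becomes the bromide and C10=C11 the bromohydrin.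

Key step: step 12

Remark on the chemistry: atoms are labelled along the target (C1 exocyclic CH2; ring A C2–C7 with C5 the CHBr, C6 the CMe2, C7 the spiro atom; ring B C7–C12 with C10 the carbinol, C11 the CHBr); (R)-pantolactone is assumed because its carbinol carbon maps onto C5 with oxygen on the side the bromine finally occupies.

Step 1
Reactants: 1 (R)-pantolactone
Product: 2 (2R)-3,3-dimethylbutane-1,2,4-triol
Conditions: LiAlH4, THF, 0 → 65 °C; Fieser work-up
Reagents that add atoms: none
Why: Hydride reduction of the lactone gives the triol (C4, C5, C7 oxygens) without touching the C5 stereocentre.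

Step 2
Reactants: 2 (2R)-3,3-dimethylbutane-1,2,4-triol
Product: 3 2-[(4R)-2,2-dimethyl-1,3-dioxolan-4-yl]-2-methylpropan-1-ol
Conditions: 2,2-dimethoxypropane, acetone, p-TsOH·H2O (cat.), 20 °C; Et3N quench
Reagents that add atoms: 2,2-dimethoxypropane, COC(C)(C)OC
Why: Equilibrating acetonide formation should favour the five-membered dioxolane over O4/O5 and leave the neopentyl C7 hydroxyl free.

Step 3
Reactants: 3 2-[(4R)-2,2-dimethyl-1,3-dioxolan-4-yl]-2-methylpropan-1-ol
Product: 4 2-[(4R)-2,2-dimethyl-1,3-dioxolan-4-yl]-2-methylpropanal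
Conditions: TEMPO (2,2,6,6-tetramethylpiperidin-1-oxyl, 10 mol%), PhI(OAc)2, CH2Cl2, 20 °C
Reagents that add atoms: none
Why: Oxoammonium (TEMPO) oxidation takes the primary alcohol to a non-enolisable aldehyde and stops there.

Step 4
Reactants: 4 2-[(4R)-2,2-dimethyl-1,3-dioxolan-4-yl]-2-methylpropanal
Product: 5 3-[(4R)-2,2-dimethyl-1,3-dioxolan-4-yl]-3-methylbutan-2-ol (both carbinol epimers)
Conditions: MeMgBr, Et2O, −78 → 0 °C; aq. NH4Cl
Reagents that add atoms: methylmagnesium bromide, C[Mg]Br
Why: Grignard addition brings in C8; the new carbinol centre is oxidised away in the next step, so its configuration is irrelevant.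

Step 5
Reactants: 5 3-[(4R)-2,2-dimethyl-1,3-dioxolan-4-yl]-3-methylbutan-2-ol
Product: 6 3-[(4R)-2,2-dimethyl-1,3-dioxolan-4-yl]-3-methylbutan-2-one
Conditions: Dess–Martin periodinane, pyridine, CH2Cl2, 0 → 20 °C
Reagents that add atoms: none
Why: Dess–Martin oxidation of the hindered secondary alcohol gives the C7 methyl ketone, with pyridine protecting the acetonide from acetic acid.

Step 6
Reactants: 6 3-[(4R)-2,2-dimethyl-1,3-dioxolan-4-yl]-3-methylbutan-2-one
Product: 7 3-[(4R)-2,2-dimethyl-1,3-dioxolan-4-yl]-3-methylbut-1-en-2-yl trifluoromethanesulfonate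
Conditions: KN(SiMe3)2, THF, −78 °C; PhNTf2, −78 → 0 °C
Reagents that add atoms: N-phenylbis(trifluoromethanesulfonimide), O=S(=O)(N(c1ccccc1)S(=O)(=O)C(F)(F)F)C(F)(F)F
Why: The ketone can enolise only toward the methyl group (C8) because C6 is quaternary, so enolate O-triflation gives a single enol triflate.

Step 7
Reactants: 7 3-[(4R)-2,2-dimethyl-1,3-dioxolan-4-yl]-3-methylbut-1-en-2-yl trifluoromethanesulfonate; 8 allyltributylstannane
Product: 9 (4R)-2,2-dimethyl-4-(2-methyl-3-methylidenehex-5-en-2-yl)-1,3-dioxolane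
Conditions: Pd(PPh3)4 (5 mol%), LiCl (3 equiv), THF, 65 °C
Reagents that add atoms: none
Why: Stille coupling of the vinyl triflate with the allylstannane (LiCl-promoted) places the allyl arm (C12, C11) on C7 and fixes the C7=C8 methylidene.

Step 8
Reactants: 9 (4R)-2,2-dimethyl-4-(2-methyl-3-methylidenehex-5-en-2-yl)-1,3-dioxolane
Product: 10 (2R)-3,3-dimethyl-4-methylidenehept-6-ene-1,2-diol
Conditions: AcOH–H2O 4:1, 40 °C
Reagents that add atoms: none
Why: Mild acid hydrolysis removes the acetonide under conditions that isolated alkenes should tolerate.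

Step 9
Reactants: 10 (2R)-3,3-dimethyl-4-methylidenehept-6-ene-1,2-diol
Product: 12 (2R)-2-(2-methyl-3-methylidenehex-5-en-2-yl)oxirane, via primary monotosylate 11 (not isolated)
Conditions: NaH (2.2 equiv), THF, 0 °C; 1-tosylimidazole (1.05 equiv), 0 → 20 °C
Reagents that add atoms: none
Why: The unhindered primary alkoxide is sulfonylated selectively and the C5 alkoxide then closes the epoxide by intramolecular Williamson displacement at C4, so the C5–O bond and its configuration are kept.

Step 10
Reactants: 12 (2R)-2-(2-methyl-3-methylidenehex-5-en-2-yl)oxirane; 13 pentane-2,4-dione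
Product: 15 (7S)-7-hydroxy-8,8-dimethyl-9-methylidenedodec-11-ene-2,4-dione, via pentane-2,4-dione 1,3-dianion 14 (not isolated)
Conditions: 13 (1.5 equiv), NaH then n-BuLi, THF, 0 °C; add 12, 0 → 20 °C; aq. NH4Cl
Reagents that add atoms: none
Why: The terminal carbanion of the Hauser-type dianion opens the epoxide by SN2 at the unhindered CH2 (C4), forming C3–C4 and leaving C5 untouched; an epoxide is used because a β-silyloxy iodide at C4 would be a poor SN2 partner.

Step 11
Reactants: 15 (7S)-7-hydroxy-8,8-dimethyl-9-methylidenedodec-11-ene-2,4-dione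
Product: 17 (7S)-7-{[tert-butyl(dimethyl)silyl]oxy}-8,8-dimethyl-9-methylidenedodec-11-ene-2,4-dione, via bis-silylated enol ether 16 (not isolated)
Conditions: crude 15, TBSOTf (2.5 equiv), 2,6-lutidine, CH2Cl2, −78 → 0 °C; then 1 M aq. citric acid–THF, 0 °C
Reagents that add atoms: tert-butyldimethylsilyl trifluoromethanesulfonate, CC(C)(C)[Si](C)(C)OS(=O)(=O)C(F)(F)F
Why: Silyl triflate silylation covers the hindered C5 hydroxyl (and, transiently, the enol), and the labile enol silyl ether is hydrolysed on mild acidic work-up, which blocks hemiketal formation between O5 and C2.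

Step 12
Reactants: 17 (7S)-7-{[tert-butyl(dimethyl)silyl]oxy}-8,8-dimethyl-9-methylidenedodec-11-ene-2,4-dione
Product: 19 (2S,4S)-4-{[tert-butyl(dimethyl)silyl]oxy}-3,3-dimethyl-2-(3-oxobutyl)-2-(prop-2-en-1-yl)cyclohexan-1-one, via cis-fused cyclobutanol 18 (not isolated)
Conditions: hν (medium-pressure mercury lamp, Pyrex filter, λ > 290 nm), degassed cyclohexane, 0.005 M, 20 °C; stop at full conversion
Reagents that add atoms: none
Why: Excitation of the hydrogen-bonded enol (C2=C9 conjugated to C10=O) leads through a 1,4-diradical in which C2 bonds to C7 and C9 then couples with C8, and the strained β-hydroxy ketone 18 opens at once by retro-aldol cleavage of C2–C9, so C7–C8 is inserted between C2 and C9 (intramolecular de Mayo reaction; closest known type: enol–alkene photocycloaddition of 1,3-diketones through a four-atom tether). Ring A closes 6-exo at C7 with the first bond, and the transient cyclobutane closes by C9–C8 radical recombination in the head-to-tail sense. C7 is set by C5: in a chair-like tether the silyloxy group is equatorial and the small enol OH, not C9, takes the axial site at C2 beside the axial C6 methyl, so C8 is axial and the allyl arm (C12) equatorial, cis to the C5 oxygen. The step needs C2 to bond to C7 and not to C8, which the four-atom tether and the gem-dimethyl group favour, and it needs C7=C8 to react before the allyl vinyl group, which would require an eight-membered closure. A Pyrex-filtered lamp is used because the enol absorbs near 280–310 nm, and irradiation is stopped at full conversion to spare the weakly absorbing diketone.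

Step 13
Reactants: 19 (2S,4S)-4-{[tert-butyl(dimethyl)silyl]oxy}-3,3-dimethyl-2-(3-oxobutyl)-2-(prop-2-en-1-yl)cyclohexan-1-one
Product: 20 tert-butyl{[(1S,3R)-2,2-dimethyl-4-methylidene-3-(3-methylbut-3-en-1-yl)-3-(prop-2-en-1-yl)cyclohexyl]oxy}dimethylsilane
Conditions: Cp2TiMe2 (5 equiv), toluene–THF, 70 °C, dark
Reagents that add atoms: dimethyltitanocene Cp2TiMe2, C[Ti+2]C.c1cc[cH-]c1.c1cc[cH-]c1
Why: Petasis methylenation (Cp2Ti=CH2 generated thermally) converts both the hindered C2 ketone and the C10 methyl ketone under non-basic conditions, which avoids aldol closure of the 1,5-diketone and installs C1.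

Step 14
Reactants: 20 tert-butyl{[(1S,3R)-2,2-dimethyl-4-methylidene-3-(3-methylbut-3-en-1-yl)-3-(prop-2-en-1-yl)cyclohexyl]oxy}dimethylsilane
Product: 21 tert-butyl(dimethyl){[(2S,6R)-1,1,9-trimethyl-5-methylidenespiro[5.5]undec-8-en-2-yl]oxy}silane
Conditions: second-generation Grubbs catalyst (H2IMes)(PCy3)Cl2Ru=CHPh (5 mol%), CH2Cl2, 40 °C
Reagents that add atoms: none
Why: Ring-closing metathesis between the allyl vinyl group and the isopropenyl group closes ring B as the trisubstituted C10=C11 cyclohexene, while the hindered exocyclic C2=C1 could only give a tetrasubstituted cyclopentene and stays out.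

Step 15
Reactants: 21 tert-butyl(dimethyl){[(2S,6R)-1,1,9-trimethyl-5-methylidenespiro[5.5]undec-8-en-2-yl]oxy}silane
Product: 22 (2S,6R)-1,1,9-trimethyl-5-methylidenespiro[5.5]undec-8-en-2-ol
Conditions: Bu4NF, THF, 50 °C
Reagents that add atoms: none
Why: Fluoride-mediated desilylation frees the C5 hydroxyl, with warming because the silyl ether is neopentylic.

Step 16
Reactants: 22 (2S,6R)-1,1,9-trimethyl-5-methylidenespiro[5.5]undec-8-en-2-ol
Product: 23 (6R)-1,1,9-trimethyl-5-methylidenespiro[5.5]undec-8-en-2-one
Conditions: Dess–Martin periodinane, pyridine, CH2Cl2, 20 °C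
Reagents that add atoms: none
Why: Dess–Martin oxidation removes the C5 stereocentre once it has set C7, so that C5 can be rebuilt with the opposite configuration.

Step 17
Reactants: 23 (6R)-1,1,9-trimethyl-5-methylidenespiro[5.5]undec-8-en-2-one
Product: 24 (2R,6R)-1,1,9-trimethyl-5-methylidenespiro[5.5]undec-8-en-2-ol
Conditions: (S)-2-methyl-CBS-oxazaborolidine [(3aS)-1-methyl-3,3-diphenyltetrahydro-1H,3H-pyrrolo[1,2-c][1,3,2]oxazaborole, 0.3 equiv], catecholborane (2 equiv), toluene, −78 → −30 °C; MeOH then aq. NaOH work-up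
Reagents that add atoms: none
Why: CBS reduction differentiates the quaternary C6 flank from the C4 methylene, so the (S)-catalyst should deliver hydride to give the (2R)-alcohol (hydroxyl trans to C12) by reagent control, needed because the two ring B methylenes on C7 offer almost no substrate bias; catecholborane spares the alkenes.

Step 18
Reactants: 24 (2R,6R)-1,1,9-trimethyl-5-methylidenespiro[5.5]undec-8-en-2-ol
Product: 25 (6R,8S)-8-bromo-3,7,7-trimethyl-11-methylidenespiro[5.5]undec-2-ene
Conditions: PPh3, CBr4, toluene, 0 → 60 °C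
Reagents that add atoms: carbon tetrabromide, BrC(Br)(Br)Br
Why: Appel reaction, in which bromide displaces the oxyphosphonium group by SN2 with inversion, should place the C5 bromine equatorial and cis to C12.

Step 19
Reactants: 25 (6R,8S)-8-bromo-3,7,7-trimethyl-11-methylidenespiro[5.5]undec-2-ene
Product: 26 (2R,3R,6R,8S)-2,8-dibromo-3,7,7-trimethyl-11-methylidenespiro[5.5]undecan-3-ol (CNP0114057.1)
Conditions: NBS (1.05 equiv), acetone–H2O 4:1, 0 °C, dark
Reagents that add atoms: N-bromosuccinimide, O=C1CCC(=O)N1Br; water, O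
Why: Bromohydrin formation on the electron-rich trisubstituted C10=C11 alkene should put the bromonium ion on the ring B face anti to C2 (the equatorial C5 bromine holds ring A so that the C1 methylene sits over C12/C11), and water then opens it anti at the more substituted C10, giving 11-Br and 10-OH trans with the target configuration.

Compound list
1 | (R)-pantolactone, (3R)-3-hydroxy-4,4-dimethyloxolan-2-one | CC1(C)COC(=O)[C@@H]1O | starting material
2 | (2R)-3,3-dimethylbutane-1,2,4-triol | OC[C@H](O)C(C)(C)CO | intermediate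
3 | 2-[(4R)-2,2-dimethyl-1,3-dioxolan-4-yl]-2-methylpropan-1-ol | CC1(C)OC[C@H](O1)C(C)(C)CO | intermediate
4 | 2-[(4R)-2,2-dimethyl-1,3-dioxolan-4-yl]-2-methylpropanal | CC1(C)OC[C@H](O1)C(C)(C)C=O | intermediate
5 | 3-[(4R)-2,2-dimethyl-1,3-dioxolan-4-yl]-3-methylbutan-2-ol, both carbinol epimers | CC1(C)OC[C@H](O1)C(C)(C)C(C)O | intermediate
6 | 3-[(4R)-2,2-dimethyl-1,3-dioxolan-4-yl]-3-methylbutan-2-one | CC1(C)OC[C@H](O1)C(C)(C)C(C)=O | intermediate
7 | 3-[(4R)-2,2-dimethyl-1,3-dioxolan-4-yl]-3-methylbut-1-en-2-yl trifluoromethanesulfonate | CC1(C)OC[C@H](O1)C(C)(C)C(=C)OS(=O)(=O)C(F)(F)F | intermediate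
8 | allyltributylstannane, tributyl(prop-2-en-1-yl)stannane | C=CC[Sn](CCCC)(CCCC)CCCC | starting material
9 | (4R)-2,2-dimethyl-4-(2-methyl-3-methylidenehex-5-en-2-yl)-1,3-dioxolane | CC1(C)OC[C@H](O1)C(C)(C)C(=C)CC=C | intermediate
10 | (2R)-3,3-dimethyl-4-methylidenehept-6-ene-1,2-diol | OC[C@H](O)C(C)(C)C(=C)CC=C | intermediate
11 | (2R)-2-hydroxy-3,3-dimethyl-4-methylidenehept-6-en-1-yl 4-methylbenzenesulfonate, present as its sodium alkoxide in the flask | Cc1ccc(cc1)S(=O)(=O)OC[C@H](O)C(C)(C)C(=C)CC=C | intermediate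
12 | (2R)-2-(2-methyl-3-methylidenehex-5-en-2-yl)oxirane | C=CCC(=C)C(C)(C)[C@@H]1CO1 | intermediate
13 | pentane-2,4-dione | CC(=O)CC(C)=O | starting material
14 | pentane-2,4-dione 1,3-dianion, lithium sodium salt, formed in the flask | [Li+].[Na+].[CH2-]C(=O)[CH-]C(C)=O | intermediate
15 | (7S)-7-hydroxy-8,8-dimethyl-9-methylidenedodec-11-ene-2,4-dione | CC(=O)CC(=O)CC[C@H](O)C(C)(C)C(=C)CC=C | intermediate
16 | (3Z,7S)-4,7-bis{[tert-butyl(dimethyl)silyl]oxy}-8,8-dimethyl-9-methylidenedodeca-3,11-dien-2-one, formed in the flask and drawn as the O2 enol ether (the O10 regioisomer hydrolyses to the same product) | CC(=O)/C=C(\O[Si](C)(C)C(C)(C)C)CC[C@H](O[Si](C)(C)C(C)(C)C)C(C)(C)C(=C)CC=C | intermediate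
17 | (7S)-7-{[tert-butyl(dimethyl)silyl]oxy}-8,8-dimethyl-9-methylidenedodec-11-ene-2,4-dione, the key-step precursor | CC(=O)CC(=O)CC[C@H](O[Si](C)(C)C(C)(C)C)C(C)(C)C(=C)CC=C | intermediate
18 | 1-[(1R,3S,6S)-3-{[tert-butyl(dimethyl)silyl]oxy}-6-hydroxy-2,2-dimethyl-1-(prop-2-en-1-yl)bicyclo[4.2.0]octan-7-yl]ethan-1-one, cis-fused cyclobutanol formed in the flask, acetyl-bearing carbon unassigned | CC(=O)C1C[C@]2(CC=C)C(C)(C)[C@@H](O[Si](C)(C)C(C)(C)C)CC[C@]12O | intermediate
19 | (2S,4S)-4-{[tert-butyl(dimethyl)silyl]oxy}-3,3-dimethyl-2-(3-oxobutyl)-2-(prop-2-en-1-yl)cyclohexan-1-one, the key-step product | O=C1CC[C@H](O[Si](C)(C)C(C)(C)C)C(C)(C)[C@]1(CCC(C)=O)CC=C | intermediate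
20 | tert-butyl{[(1S,3R)-2,2-dimethyl-4-methylidene-3-(3-methylbut-3-en-1-yl)-3-(prop-2-en-1-yl)cyclohexyl]oxy}dimethylsilane | C=C1CC[C@H](O[Si](C)(C)C(C)(C)C)C(C)(C)[C@]1(CCC(C)=C)CC=C | intermediate
21 | tert-butyl(dimethyl){[(2S,6R)-1,1,9-trimethyl-5-methylidenespiro[5.5]undec-8-en-2-yl]oxy}silane | C=C1CC[C@H](O[Si](C)(C)C(C)(C)C)C(C)(C)[C@@]12CCC(C)=CC2 | intermediate
22 | (2S,6R)-1,1,9-trimethyl-5-methylidenespiro[5.5]undec-8-en-2-ol | C=C1CC[C@H](O)C(C)(C)[C@@]12CCC(C)=CC2 | intermediate
23 | (6R)-1,1,9-trimethyl-5-methylidenespiro[5.5]undec-8-en-2-one | C=C1CCC(=O)C(C)(C)[C@@]12CCC(C)=CC2 | intermediate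
24 | (2R,6R)-1,1,9-trimethyl-5-methylidenespiro[5.5]undec-8-en-2-ol | C=C1CC[C@@H](O)C(C)(C)[C@@]12CCC(C)=CC2 | intermediate
25 | (6R,8S)-8-bromo-3,7,7-trimethyl-11-methylidenespiro[5.5]undec-2-ene | C=C1CC[C@H](Br)C(C)(C)[C@@]12CCC(C)=CC2 | intermediate
26 | (2R,3R,6R,8S)-2,8-dibromo-3,7,7-trimethyl-11-methylidenespiro[5.5]undecan-3-ol | C=C1CC[C@H](Br)C(C)(C)[C@@]12CC[C@@](C)(O)[C@H](Br)C2 | target

Total step count: 19. Longest linear sequence: 19 steps (1 to 26); compounds 8 and 13 enter as purchased reagents.

Steps most likely to fail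

Step 12. The free diketone is a mobile mixture of enol tautomers on a flexible chain: addition to the hindered C7 may be slow, bonding may go in the crossed sense (C2 to C8), and the 1,5-diketone may be photolysed further once it forms. The fallback is the two-stage enol-ester variant, which fixes the chromophore and keeps the diketone out of the light. Setting out from 17, acetylation (Ac2O, Et3N, DMAP, CH2Cl2) should give the enol acetate at O2, (3Z,7S)-7-{[tert-butyl(dimethyl)silyl]oxy}-8,8-dimethyl-9-methylidene-2-oxododeca-3,11-dien-4-yl acetate F1; the O10 regioisomer cannot reach the alkene and is separated and returned to 17 with K2CO3 in MeOH. Irradiation of F1 (λ > 290 nm, acetone as sensitiser) should give the cis-fused cyclobutyl acetate F2, which cannot fragment under the lamp. K2CO3 in MeOH then removes the acetate, the cyclobutanolate opens by retro-aldol cleavage, and the route is rejoined at 19.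

Step 18. Backside attack at C5 is neopentylic; loss of the oxyphosphonium group by E2 toward C4, or ionisation with a 1,2-methyl shift from C6, may outrun substitution. The fallback separates activation from displacement, so that a far better leaving group meets a free bromide at low temperature. Setting out from 24, Tf2O and 2,6-lutidine in CH2Cl2 at −78 °C should give (2R,6R)-1,1,9-trimethyl-5-methylidenespiro[5.5]undec-8-en-2-yl trifluoromethanesulfonate F3, which is treated without warming with Bu4NBr in toluene (−40 → 0 °C). SN2 inversion comes back to the route at 25.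

Step 19. The bromonium ion may form on the ring B face syn to C2 instead of anti, which would give the (10S,11S) bromohydrin after anti opening by water. The fallback is stereochemically complementary: it delivers oxygen, not bromine, to whichever face electrophiles prefer. Setting out from 25, mCPBA with NaHCO3 in CH2Cl2 at 0 °C should epoxidise the trisubstituted alkene on that same syn face, giving the C10–C11 epoxide of 25 with oxygen cis to C2 across ring B (C10 R, C11 S by the atom labels used here) F4. Li2NiBr4 in THF then opens F4 with bromide at the secondary C11 with inversion, which gives 26 directly.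

Further compounds
F1 | step 12 | (3Z,7S)-7-{[tert-butyl(dimethyl)silyl]oxy}-8,8-dimethyl-9-methylidene-2-oxododeca-3,11-dien-4-yl acetate | CC(=O)/C=C(\OC(C)=O)CC[C@H](O[Si](C)(C)C(C)(C)C)C(C)(C)C(=C)CC=C
F2 | step 12 | (1R,3S,6S)-7-acetyl-3-{[tert-butyl(dimethyl)silyl]oxy}-2,2-dimethyl-1-(prop-2-en-1-yl)bicyclo[4.2.0]octan-6-yl acetate, cis-fused, acetyl-bearing carbon unassigned | CC(=O)C1C[C@]2(CC=C)C(C)(C)[C@@H](O[Si](C)(C)C(C)(C)C)CC[C@]12OC(C)=O
F3 | step 18 | (2R,6R)-1,1,9-trimethyl-5-methylidenespiro[5.5]undec-8-en-2-yl trifluoromethanesulfonate | C=C1CC[C@@H](OS(=O)(=O)C(F)(F)F)C(C)(C)[C@@]12CCC(C)=CC2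
F4 | step 19 | C10–C11 epoxide of 25 with oxygen on the ring B face cis to C2 (C10 R, C11 S by the atom labels used here) | C=C1CC[C@H](Br)C(C)(C)[C@@]12CC[C@@]3(C)O[C@H]3C2
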